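## Retrosynthetic overview

1. The target is reached from its dodecamethyl ether by global O-demethylation with BBr3.
2. The ring D–O–ring E bond is cut next: Ullmann C–O coupling of a hindered tetramer phenol with 5-iodo-1,2,3-trimethoxybenzene.
3. The ring C–O–D, B–O–C and A–O–B bonds are each cut the same way: SNAr of a 2,6-dimethoxyphenoxide on 4-fluoro-2,6-dimethoxybenzaldehyde, followed by Dakin-type CHO→OH oxidation to unmask the next hindered phenol.
4. The chain starts from 2,4,6-trimethoxyphenol (ring A).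
5. No ring is built; five purchased benzene rings are joined in the order A, B, C, D, E.

Assumption: the target has no stereocentre (it is achiral), so no stereocontrol is needed; compounds 1, 2 and 12 are taken as purchasable.

## Route

Step 1
Reactants: 1 2,4,6-trimethoxyphenol; 2 4-fluoro-2,6-dimethoxybenzaldehyde
Product: 3 2,6-dimethoxy-4-(2,4,6-trimethoxyphenoxy)benzaldehyde
Conditions: Cs2CO3 (2 equiv), DMSO, 100 °C, Ar, 16 h
Reagents that add atoms: none
Why: Nucleophilic aromatic substitution (SNAr), in which the cesium phenoxide of 1 attacks the unhindered fluorine-bearing carbon of 2, activated by the para formyl group, and fluoride leaves; no stereocentre is formed.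

Step 2
Reactants: 3 2,6-dimethoxy-4-(2,4,6-trimethoxyphenoxy)benzaldehyde
Product: 5 2,6-dimethoxy-4-(2,4,6-trimethoxyphenoxy)phenol, via A–B aryl formate 4 (not isolated)
Conditions: mCPBA (1.3 equiv), CH2Cl2, 0 °C to rt; aq. Na2S2O3/NaHCO3 wash; then K2CO3 (0.2 equiv), MeOH, rt, Ar
Reagents that add atoms: mCPBA (3-chloroperoxybenzoic acid), O=C(OO)c1cccc(Cl)c1
Why: Dakin-type Baeyer–Villiger oxidation, in which the electron-rich 2,6-dimethoxy-4-aryloxyphenyl group migrates to give aryl formate 4, whose base-catalysed methanolysis frees the hindered phenol; no stereocentre is formed.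

Step 3
Reactants: 5 2,6-dimethoxy-4-(2,4,6-trimethoxyphenoxy)phenol; 2 4-fluoro-2,6-dimethoxybenzaldehyde (1.3 equiv)
Product: 6 4-[2,6-dimethoxy-4-(2,4,6-trimethoxyphenoxy)phenoxy]-2,6-dimethoxybenzaldehyde
Conditions: Cs2CO3 (2 equiv), DMSO, 100 °C, Ar, 16 h
Reagents that add atoms: none
Why: The same SNAr as step 1, since phenol 5 has the same 2,6-dimethoxyphenol head group as 1 and the electrophile is unchanged; no stereocentre is formed.

Step 4
Reactants: 6 4-[2,6-dimethoxy-4-(2,4,6-trimethoxyphenoxy)phenoxy]-2,6-dimethoxybenzaldehyde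
Product: 8 4-[2,6-dimethoxy-4-(2,4,6-trimethoxyphenoxy)phenoxy]-2,6-dimethoxyphenol, via A–B–C aryl formate 7 (not isolated)
Conditions: mCPBA (1.3 equiv), CH2Cl2, 0 °C to rt; aq. Na2S2O3/NaHCO3 wash; then K2CO3 (0.2 equiv), MeOH, rt, Ar
Reagents that add atoms: mCPBA (3-chloroperoxybenzoic acid), O=C(OO)c1cccc(Cl)c1
Why: Dakin-type Baeyer–Villiger oxidation as in step 2, with aryl migration favoured by the two ortho methoxy groups and the para aryloxy group, followed by formate methanolysis; no stereocentre is formed.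

Step 5
Reactants: 8 4-[2,6-dimethoxy-4-(2,4,6-trimethoxyphenoxy)phenoxy]-2,6-dimethoxyphenol; 2 4-fluoro-2,6-dimethoxybenzaldehyde (1.3 equiv)
Product: 9 4-{4-[2,6-dimethoxy-4-(2,4,6-trimethoxyphenoxy)phenoxy]-2,6-dimethoxyphenoxy}-2,6-dimethoxybenzaldehyde
Conditions: Cs2CO3 (2 equiv), DMSO, 100 °C, Ar, 16 h
Reagents that add atoms: none
Why: Third SNAr of a 2,6-dimethoxyphenoxide on the para-formyl-activated aryl fluoride, adding ring D; no stereocentre is formed.

Step 6
Reactants: 9 4-{4-[2,6-dimethoxy-4-(2,4,6-trimethoxyphenoxy)phenoxy]-2,6-dimethoxyphenoxy}-2,6-dimethoxybenzaldehyde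
Product: 11 4-{4-[2,6-dimethoxy-4-(2,4,6-trimethoxyphenoxy)phenoxy]-2,6-dimethoxyphenoxy}-2,6-dimethoxyphenol, via A–B–C–D aryl formate 10 (not isolated)
Conditions: mCPBA (1.2 equiv), CH2Cl2, 0 °C to rt; aq. Na2S2O3/NaHCO3 wash; then K2CO3 (0.2 equiv), MeOH, rt, Ar
Reagents that add atoms: mCPBA (3-chloroperoxybenzoic acid), O=C(OO)c1cccc(Cl)c1
Why: Dakin-type Baeyer–Villiger oxidation and formate methanolysis as in steps 2 and 4, unmasking the hindered phenol of ring D; no stereocentre is formed.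

Step 7
Reactants: 11 4-{4-[2,6-dimethoxy-4-(2,4,6-trimethoxyphenoxy)phenoxy]-2,6-dimethoxyphenoxy}-2,6-dimethoxyphenol; 12 5-iodo-1,2,3-trimethoxybenzene (2 equiv)
Product: 13 5-{4-[4-(2,6-dimethoxy-4-(2,4,6-trimethoxyphenoxy)phenoxy)-2,6-dimethoxyphenoxy]-2,6-dimethoxyphenoxy}-1,2,3-trimethoxybenzene (dodecamethyl ether of the target)
Conditions: CuI (20 mol %), picolinic acid (40 mol %), K3PO4 (3 equiv), DMSO, 100 °C, Ar, 24 h
Reagents that add atoms: none
Why: Ullmann-type C–O coupling, for which the CuI/picolinic acid system tolerates 2,6-disubstituted phenols and electron-rich aryl iodides, with the cheap iodide 12 in excess; no stereocentre is formed.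

Step 8
Reactants: 13 dodecamethyl ether of the target
Product: 15 5-{4-[4-(2,6-dihydroxy-4-(2,4,6-trihydroxyphenoxy)phenoxy)-2,6-dihydroxyphenoxy]-2,6-dihydroxyphenoxy}benzene-1,2,3-triol (target CNP0308003.0), via per-O-dibromoboryl pentamer 14 (not isolated)
Conditions: BBr3 (1 M in CH2Cl2, 30 equiv), CH2Cl2, −78 °C to rt, 24 h, Ar; ice-water quench, EtOAc extraction; Sephadex LH-20, degassed MeOH
Reagents that add atoms: none
Why: Lewis-acid ether cleavage, in which BBr3 binds each methoxy oxygen and bromide removes the methyl group by SN2 while the diaryl ether bonds cannot react this way, and hydrolysis of the aryloxyboron bromides 14 frees the twelve phenols; no stereocentre is formed.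

## Compound list

1 | 2,4,6-trimethoxyphenol (ring A) | COc1cc(OC)c(O)c(OC)c1 | starting material
2 | 4-fluoro-2,6-dimethoxybenzaldehyde (source of rings B, C and D) | COc1cc(F)cc(OC)c1C=O | starting material
3 | 2,6-dimethoxy-4-(2,4,6-trimethoxyphenoxy)benzaldehyde | COc1cc(OC)c(Oc2cc(OC)c(C=O)c(OC)c2)c(OC)c1 | intermediate
4 | 2,6-dimethoxy-4-(2,4,6-trimethoxyphenoxy)phenyl formate (not isolated) | COc1cc(OC)c(Oc2cc(OC)c(OC=O)c(OC)c2)c(OC)c1 | intermediate
5 | 2,6-dimethoxy-4-(2,4,6-trimethoxyphenoxy)phenol | COc1cc(OC)c(Oc2cc(OC)c(O)c(OC)c2)c(OC)c1 | intermediate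
6 | 4-[2,6-dimethoxy-4-(2,4,6-trimethoxyphenoxy)phenoxy]-2,6-dimethoxybenzaldehyde | COc1cc(OC)c(Oc2cc(OC)c(Oc3cc(OC)c(C=O)c(OC)c3)c(OC)c2)c(OC)c1 | intermediate
7 | 4-[2,6-dimethoxy-4-(2,4,6-trimethoxyphenoxy)phenoxy]-2,6-dimethoxyphenyl formate (not isolated) | COc1cc(OC)c(Oc2cc(OC)c(Oc3cc(OC)c(OC=O)c(OC)c3)c(OC)c2)c(OC)c1 | intermediate
8 | 4-[2,6-dimethoxy-4-(2,4,6-trimethoxyphenoxy)phenoxy]-2,6-dimethoxyphenol | COc1cc(OC)c(Oc2cc(OC)c(Oc3cc(OC)c(O)c(OC)c3)c(OC)c2)c(OC)c1 | intermediate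
9 | 4-{4-[2,6-dimethoxy-4-(2,4,6-trimethoxyphenoxy)phenoxy]-2,6-dimethoxyphenoxy}-2,6-dimethoxybenzaldehyde | COc1cc(OC)c(Oc2cc(OC)c(Oc3cc(OC)c(Oc4cc(OC)c(C=O)c(OC)c4)c(OC)c3)c(OC)c2)c(OC)c1 | intermediate
10 | 4-{4-[2,6-dimethoxy-4-(2,4,6-trimethoxyphenoxy)phenoxy]-2,6-dimethoxyphenoxy}-2,6-dimethoxyphenyl formate (not isolated) | COc1cc(OC)c(Oc2cc(OC)c(Oc3cc(OC)c(Oc4cc(OC)c(OC=O)c(OC)c4)c(OC)c3)c(OC)c2)c(OC)c1 | intermediate
11 | 4-{4-[2,6-dimethoxy-4-(2,4,6-trimethoxyphenoxy)phenoxy]-2,6-dimethoxyphenoxy}-2,6-dimethoxyphenol | COc1cc(OC)c(Oc2cc(OC)c(Oc3cc(OC)c(Oc4cc(OC)c(O)c(OC)c4)c(OC)c3)c(OC)c2)c(OC)c1 | intermediate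
12 | 5-iodo-1,2,3-trimethoxybenzene (ring E) | COc1cc(I)cc(OC)c1OC | starting material
13 | 5-{4-[4-(2,6-dimethoxy-4-(2,4,6-trimethoxyphenoxy)phenoxy)-2,6-dimethoxyphenoxy]-2,6-dimethoxyphenoxy}-1,2,3-trimethoxybenzene | COc1cc(OC)c(Oc2cc(OC)c(Oc3cc(OC)c(Oc4cc(OC)c(Oc5cc(OC)c(OC)c(OC)c5)c(OC)c4)c(OC)c3)c(OC)c2)c(OC)c1 | intermediate
14 | dodecakis-O-(dibromoboryl) derivative of the target (idealised formula for the mixed aryloxyboron bromides, not isolated) | BrB(Br)Oc1cc(OB(Br)Br)c(Oc2cc(OB(Br)Br)c(Oc3cc(OB(Br)Br)c(Oc4cc(OB(Br)Br)c(Oc5cc(OB(Br)Br)c(OB(Br)Br)c(OB(Br)Br)c5)c(OB(Br)Br)c4)c(OB(Br)Br)c3)c(OB(Br)Br)c2)c(OB(Br)Br)c1 | intermediate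
15 | 5-{4-[4-(2,6-dihydroxy-4-(2,4,6-trihydroxyphenoxy)phenoxy)-2,6-dihydroxyphenoxy]-2,6-dihydroxyphenoxy}benzene-1,2,3-triol (achiral) | Oc1cc(O)c(Oc2cc(O)c(Oc3cc(O)c(Oc4cc(O)c(Oc5cc(O)c(O)c(O)c5)c(O)c4)c(O)c3)c(O)c2)c(O)c1 | target

## Step count and risks

Total step count: 8. Longest linear sequence: 8 steps (1 to 15).

The three steps most likely to fail:

Step 7 (Ullmann coupling of the hindered, electron-rich tetramer phenol with an electron-rich aryl iodide). If the copper-catalysed coupling stalls or gives reduction of 12, ring E is added without copper. The fallback sets out from 11. Phenol 11 and aldehyde 2 under the SNAr conditions of step 1 give the pentamer aldehyde F1. mCPBA followed by K2CO3/MeOH, as in step 2, gives by way of the pentamer aryl formate F2 the pentamer phenol F3, which carries eleven methoxy groups and a free 4-OH on ring E. BBr3 in CH2Cl2 converts F3 into the same borylated species 14, where the fallback comes back to the route; the aqueous quench then gives 15. This costs one extra step.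

Step 8 (twelvefold demethylation and isolation of an air-sensitive dodecaphenol). If 15 cannot be obtained pure because of partial demethylation, retained boron or oxidation during chromatography, the product is captured as a stable derivative instead of being isolated directly. The fallback sets out from 13. After the BBr3 reaction and quench the crude polyphenol is acetylated at once (Ac2O, pyridine, DMAP cat., rt) to the dodecaacetate F4, which is purified on silica gel. F4 is then cleaved under non-oxidising acidic conditions (HCl in degassed MeOH, made from AcCl, rt to 40 °C), and evaporation gives 15, where the fallback comes back to the route.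

Step 6 (peracid oxidation of the tetramer aldehyde, where four electron-rich rings compete with the formyl group for mCPBA). If over-oxidation to quinones dominates, the aldehyde is given up as the masked phenol for ring D. The fallback sets out from 8 and replaces steps 5 and 6. Bought 4-bromo-2,6-dimethoxyphenol F5 is benzylated (BnBr, K2CO3, DMF, rt) to 2-(benzyloxy)-5-bromo-1,3-dimethoxybenzene F6. Ullmann coupling of 8 with F6 (CuI, picolinic acid, K3PO4, DMSO, 110 °C) gives the tetramer benzyl ether F7. Hydrogenolysis (H2, Pd/C, EtOAc/MeOH, rt) gives 11, where the fallback comes back to the route.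

## Further compounds

F1 | step 7 | 4-{4-[4-(2,6-dimethoxy-4-(2,4,6-trimethoxyphenoxy)phenoxy)-2,6-dimethoxyphenoxy]-2,6-dimethoxyphenoxy}-2,6-dimethoxybenzaldehyde (pentamer aldehyde) | COc1cc(OC)c(Oc2cc(OC)c(Oc3cc(OC)c(Oc4cc(OC)c(Oc5cc(OC)c(C=O)c(OC)c5)c(OC)c4)c(OC)c3)c(OC)c2)c(OC)c1
F2 | step 7 | pentamer aryl formate (formate ester of F3, not isolated) | COc1cc(OC)c(Oc2cc(OC)c(Oc3cc(OC)c(Oc4cc(OC)c(Oc5cc(OC)c(OC=O)c(OC)c5)c(OC)c4)c(OC)c3)c(OC)c2)c(OC)c1
F3 | step 7 | 4-{4-[4-(2,6-dimethoxy-4-(2,4,6-trimethoxyphenoxy)phenoxy)-2,6-dimethoxyphenoxy]-2,6-dimethoxyphenoxy}-2,6-dimethoxyphenol (pentamer phenol) | COc1cc(OC)c(Oc2cc(OC)c(Oc3cc(OC)c(Oc4cc(OC)c(Oc5cc(OC)c(O)c(OC)c5)c(OC)c4)c(OC)c3)c(OC)c2)c(OC)c1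
F4 | step 8 | dodecaacetate of the target | CC(=O)Oc1cc(OC(C)=O)c(Oc2cc(OC(C)=O)c(Oc3cc(OC(C)=O)c(Oc4cc(OC(C)=O)c(Oc5cc(OC(C)=O)c(OC(C)=O)c(OC(C)=O)c5)c(OC(C)=O)c4)c(OC(C)=O)c3)c(OC(C)=O)c2)c(OC(C)=O)c1
F5 | step 6 | 4-bromo-2,6-dimethoxyphenol (bought) | COc1cc(Br)cc(OC)c1O
F6 | step 6 | 2-(benzyloxy)-5-bromo-1,3-dimethoxybenzene | COc1cc(Br)cc(OC)c1OCc1ccccc1
F7 | step 6 | 2-(benzyloxy)-5-{4-[2,6-dimethoxy-4-(2,4,6-trimethoxyphenoxy)phenoxy]-2,6-dimethoxyphenoxy}-1,3-dimethoxybenzene (tetramer benzyl ether) | COc1cc(OC)c(Oc2cc(OC)c(Oc3cc(OC)c(Oc4cc(OC)c(OCc5ccccc5)c(OC)c4)c(OC)c3)c(OC)c2)c(OC)c1
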